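The small charge of initiator, 2.5 mol% in Thursday's flask, was where I began, because the first reading of target, 28.1%, already stood 11.2 times above it. So a chain had been at work in the first hours, with starting material caught by initiating radical, chain carrier meeting partner, and the radical handed on.

| flask | starting material | partner | protic impurity | initiator | temperature | remark | time |
|---|---|---|---|---|---|---|---|
| Thursday's | 1.3 M | 0.95 equiv | 0.26 M | 2.5 mol% | 0 °C | the very flask that is asked about, followed so far |  |
| Monday's | 1.3 M | 0.95 equiv | 0.26 M | 3.8 mol% | 6 °C | run made earlier |  |
| flask | 1.3 M | 0.950 equiv | 0.260 M | 2.5 mol% | 0 °C |  | 3.0 d |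

| run | time / h | target / % |
|---|---|---|
| Thursday's | 3.00 | 28.1 |
| Thursday's | 5.00 | 25.0 |
| Thursday's | 8.00 | 23.1 |
| Thursday's | 12.0 | 23.0 |
| Thursday's | 20.0 | 22.0 |
| Thursday's | 30.0 | 22.7 |
| Thursday's | 40.0 | 21.1 |
| Monday's | 4.00 | 31.5 |
| Monday's | 8.00 | 29.3 |
| Monday's | 12.0 | 30.2 |
| Monday's | 15.0 | 29.8 |
| Monday's | 20.0 | 30.3 |
| Monday's | 25.0 | 29.9 |
| Monday's | 30.0 | 31.3 |

(readings scatter by 1 percentage point)

- in percentages every species weighs as the starting material in it: one ended chains or self-condensation product counts as two
- what is taken out of target is counted as made
- the numbers in the tables scatter by 1 percentage point (one standard deviation)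
- what may be going on: initiator -> 2 initiating radical; starting material + initiating radical -> chain carrier; partner + chain carrier -> target + initiating radical; 2 chain carrier -> ended chains; 2 starting material -> self-condensation product; target <-> isomer of the product; partner + protic impurity -> quenched reagent

- summer: at 3.0 d take out 90% of the target then present, then wait 20 h
- spring: change nothing and wait 20 h more
- dawn: at 3.0 d raise the temperature by 20 K, then wait 20 h

- target, in percent of the starting material first charged, at 3.0 d
- which option adds most target ("none" when 2 percentage points or less is all one gets) (summer / spring / dawn / none)
- target present, with what was taken out counted in, in percent of the starting material first charged, after spring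
- target present, with what was taken out counted in, in percent of the starting material first charged, after dawn

In the middle of Thursday's run the target fell, to 23.1% at 8.00 h, and of the steps that may be going on, the one that takes target away is its passing into isomer. From 12.0 h to 40.0 h the readings averaged 22.2%, so I took this plateau as equilibrium, thermodynamic control after a kinetic start, and expected it to stand at 3.0 d, with spring adding nothing.

What I carried forward was the hidden share, the part of target plus isomer that lies as isomer. The first reading stood 5.9 percentage points above the plateau, which gave a share of 21.0%. I took this for a low estimate, since the fall may have begun before that reading. Taking out 90% of the target lets the isomer return in proportion, which I reckoned at 4.2 points. In Monday's flask, warmer though also richer in initiator, the first reading, at 4.00 h, stood just 1.4 points above its own plateau, with a scatter of 1 point on each reading, and I took this as a faint hint that warmth holds less isomer. So I committed to dawn, with a gain near 5.9 points.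

The forecast gave 21.8% now, 21.7% after spring and 22% after dawn, and named summer as best, holding that “Warming restarts no chain and only shifts the equilibrium slightly”.

The flask gave 21.8% at 3.0 d, 21.8% after spring and 32.2% after dawn. Dawn was best at 10 points, against 6.8 points for summer and 0 points for spring.

    initiator → 2 initiating radical (k = 1.30 × 10⁻⁴ /min, Ea = 100 kJ/mol)
    starting material + initiating radical → chain carrier (k = 17000 /M/min, Ea = 35.0 kJ/mol)
    partner + chain carrier → target + initiating radical (k = 26000 /M/min, Ea = 38.0 kJ/mol)
    2 chain carrier → ended chains (k = 4.40 × 10⁶ /M/s, Ea = 15.0 kJ/mol)
    2 starting material → self-condensation product (k = 0.0160 /M/min, Ea = 73.0 kJ/mol)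
    target ⇌ isomer of the product (K = 0.530, k = 0.00190 /min, Ea = 99.0 kJ/mol, ΔH = −90.0 kJ/mol)
    partner + protic impurity → quenched reagent (k = 0.00530 /M/min, Ea = 59.0 kJ/mol)
    (constants at 0 °C)

In Thursday's flask the forward half-life of target into isomer, 0.25 d, was short against the 3.0 d, and at that time 21.8% of target stood beside 11.6% of isomer. The hidden share there, reckoned from these two amounts and not from readings, was 34.6%, where the readings had given me 21.0%. In the neighbouring repeat at 25 °C, 36.6% of target stood beside 0.699% of isomer at 3.00 d, a hidden share of 1.87%.

The numbers in the tables come from a simulation with made-up constants, and the scatter is random.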